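**Retrosynthetic overview**
The target's upper unit (rings A, B, C) is (2R,3S,4S) and the lower unit (rings D, E, F) is (−)-epicatechin (2R,3R). The last step is one hydrogenolysis that removes seven benzyl ethers and two aryl bromine caps.
Key disconnection: C4 (ring C)–C6 (ring D) and, in the same operation, O1–C2 of ring C. This leads back to an acyclic, chalcone-derived 2-hydroxyaryl epoxy alcohol and to 8-bromo-penta-O-benzylepicatechin.
Enabling feature: C4 is benzylic to ring A, ortho to O1 (on C8a) and para to the C7 oxygen, so it ionises to a quinone-methide-type cation. C2 is benzylic to ring B and para to the C4' oxygen, so the oxirane opens at C2. C6 of ring D lies between the C5 and C7 oxygens and para to O1 of ring F.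
The epoxy alcohol comes from a Claisen–Schmidt chalcone by Juliá–Colonna epoxidation (sets C3 and, through later inversion, C2), ketone reduction and release of the phenol.
Ring order: rings A, B and D/E/F are bought in; the oxirane (temporary ring) forms in step 4; ring C forms last, in step 10.

Key step: step 10

Remark: flavan numbering is used throughout, and the carbinol carbon of 7, 8 and 13 (the later C4) is carried as a mixture of both epimers and written without a stereo mark, because it becomes planar in step 10.

**Step 1**
Reactants: 1 1-(5-bromo-2,4-dihydroxyphenyl)ethan-1-one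
Product: 2 1-[4-(benzyloxy)-5-bromo-2-hydroxyphenyl]ethan-1-one
Conditions: BnBr (1.05 equiv), K2CO3 (1.1 equiv), acetone, reflux
Reagents that add atoms: benzyl bromide, BrCc1ccccc1
Why: Williamson etherification; the 2-hydroxyl is hydrogen-bonded to the acetyl carbonyl, so one equivalent of base and benzyl bromide should alkylate only the more acidic 4-hydroxyl next to bromine.

**Step 2**
Reactants: 2 1-[4-(benzyloxy)-5-bromo-2-hydroxyphenyl]ethan-1-one
Product: 3 1-[2-(allyloxy)-4-(benzyloxy)-5-bromophenyl]ethan-1-one
Conditions: allyl bromide (1.5 equiv), K2CO3, DMF, 60 °C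
Reagents that add atoms: allyl bromide, C=CCBr
Why: Williamson etherification under more forcing conditions caps the chelated phenol as an allyl ether, which survives aldol, peroxide and hydride conditions and can later be removed without acid.

**Step 3**
Reactants: 3 1-[2-(allyloxy)-4-(benzyloxy)-5-bromophenyl]ethan-1-one; 4 4-(benzyloxy)benzaldehyde
Product: 5 (E)-1-[2-(allyloxy)-4-(benzyloxy)-5-bromophenyl]-3-[4-(benzyloxy)phenyl]prop-2-en-1-one
Conditions: KOH, EtOH/THF, 20 °C
Reagents that add atoms: none
Why: Claisen–Schmidt condensation of a methyl ketone with a non-enolisable aldehyde, in which E1cB dehydration should give only the (E)-enone.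

**Step 4**
Reactants: 5 (E)-chalcone
Product: 6 [2-(allyloxy)-4-(benzyloxy)-5-bromophenyl]{(2R,3S)-3-[4-(benzyloxy)phenyl]oxiran-2-yl}methanone
Conditions: poly-L-leucine, urea–H2O2, DBU, THF, 20 °C
Reagents that add atoms: hydrogen peroxide (from its urea adduct), OO
Why: Juliá–Colonna epoxidation (nucleophilic Weitz–Scheffer-type epoxidation inside the peptide helix), for which poly-L-leucine is known to give the (2R,3S)-epoxide of chalcones; this sets the C–O bond of the later C3 and, in the sense to be inverted, the later C2, while the allyl ether is inert to hydroperoxide anion.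

**Step 5**
Reactants: 6 (2R,3S)-epoxy ketone
Product: 7 [2-(allyloxy)-4-(benzyloxy)-5-bromophenyl]{(2S,3S)-3-[4-(benzyloxy)phenyl]oxiran-2-yl}methanol (both carbinol epimers)
Conditions: NaBH4, THF/MeOH, −10 °C
Reagents that add atoms: none
Why: Borohydride 1,2-reduction of the ketone leaves the oxirane untouched (its descriptor changes only through the priority rules), and the new carbinol centre needs no control because it becomes planar in step 10.

**Step 6**
Reactants: 7 allyl-protected epoxy alcohol
Product: 8 5-(benzyloxy)-4-bromo-2-[{(2S,3S)-3-[4-(benzyloxy)phenyl]oxiran-2-yl}(hydroxy)methyl]phenol (both carbinol epimers)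
Conditions: Pd(PPh3)4 (3 mol %), morpholine (3 equiv), THF, 20 °C; short plug of Et3N-deactivated silica, used at once
Reagents that add atoms: none
Why: Tsuji–Trost-type deallylation, in which zerovalent palladium ionises the aryl allyl ether and morpholine traps the π-allyl complex, so the phenol is released without acid and the oxirane, the benzylic alcohol and the aryl bromide should survive at room temperature.

**Step 7**
Reactants: 9 (−)-epicatechin
Product: 10 5,7,3',4'-tetra-O-benzyl-(−)-epicatechin
Conditions: BnBr (4.4 equiv), K2CO3, DMF, 0 → 20 °C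
Reagents that add atoms: benzyl bromide, BrCc1ccccc1
Why: Williamson etherification of the four phenols with a weak base, which leaves the less acidic secondary 3-hydroxyl free and avoids base-induced epimerisation at C2.

**Step 8**
Reactants: 10 5,7,3',4'-tetra-O-benzyl-(−)-epicatechin
Product: 11 8-bromo-5,7,3',4'-tetra-O-benzyl-(−)-epicatechin
Conditions: NBS (1.0 equiv), CH2Cl2, −78 → 0 °C
Reagents that add atoms: N-bromosuccinimide, O=C1CCC(=O)N1Br
Why: Electrophilic aromatic bromination, for which C8 is known as the most reactive position of ring D in 5,7-di-O-benzyl flavan-3-ols, so one equivalent of NBS at low temperature should cap C8 only.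

**Step 9**
Reactants: 11 8-bromo-5,7,3',4'-tetra-O-benzyl-(−)-epicatechin
Product: 12 8-bromo-3,5,7,3',4'-penta-O-benzyl-(−)-epicatechin
Conditions: NaH, BnBr, DMF, 0 → 20 °C
Reagents that add atoms: benzyl bromide, BrCc1ccccc1
Why: Williamson etherification of the sodium alkoxide removes the only competing oxygen nucleophile of this fragment and uses a group that falls in the final hydrogenolysis.

**Step 10**
Reactants: 8 free-phenol epoxy alcohol; 12 8-bromo-3,5,7,3',4'-penta-O-benzyl-(−)-epicatechin
Product: 15 protected, doubly bromine-capped biflavanoid, via flavan-3,4-diol 13 (not isolated), via flavan-4-yl cation 14 (not isolated)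
Conditions: 12 (2 equiv), BF3·OEt2 (30 mol %), 4 Å MS, CH2Cl2, −78 °C, slow addition of 8, then −30 °C
Reagents that add atoms: none
Why: Proposed new method: BF3 first activates the strained oxirane of 8, whose C2–O bond is weakened by the para-benzyloxy group of ring B, so the free ring A phenol (the later O1) opens it at C2 and closes ring C in a 6-endo-tet mode to give flavan-3,4-diol 13, and on warming the C4 hydroxyl of 13, benzylic to ring A and placed ortho to O1 and para to the C7 benzyloxy group, leaves as water to give the quinone-methide-type cation 14, which is captured by C6 of ring D of 12 in a Friedel–Crafts alkylation. The closest known reaction types are the acid-catalysed 6-endo cyclisation of 2-hydroxyaryl-substituted aryl epoxides to flavan-3-ols and the Lewis-acid condensation of flavan-3,4-diols or their 4-ethers and 4-esters with flavan-3-ols that carry a halogen cap at C8; only their merger into one operation from an acyclic precursor is new. C2 is set by anti attack (inversion) on the (3S)-oxirane carbon through a chair-like array with the ring B aryl group and the C3 oxygen both equatorial, an arrangement that a looser, cation-like opening should also prefer, while C3 keeps its C–O bond and hence the configuration set in step 4. C4 is set by attack of the arene on the α face of the half-chair cation 14, opposite to the boron-complexed 3β oxygen, which places the very bulky di-ortho-benzyloxy aryl group equatorial (2,3-trans-3,4-trans), and both carbinol epimers of 8 converge because this carbon becomes planar. Site selectivity on the nucleophile is secured by the bromine at C8 of 12, which leaves C6 as the only free position of ring D, and self-condensation of the electrophile is held back by the bromine at C6 of ring A, by the excess of 12 and by the slow addition of 8. The 6-endo course is favoured over 5-exo closure at C3 by benzylic stabilisation at C2 and by the electron-withdrawing carbinol carbon next to C3.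

**Step 11**
Reactants: 15 protected, doubly bromine-capped biflavanoid
Product: 16 target
Conditions: H2 (1 atm), Pd(OH)2/C, NaOAc (2.5 equiv), THF/MeOH/H2O, 20 °C; Sephadex LH-20
Reagents that add atoms: none
Why: Catalytic hydrogenolysis cleaves the seven benzyl ethers and hydrodehalogenates both aryl bromides in one operation, while sodium acetate buffers the hydrogen bromide and no stereocentre is touched because the interflavan bond of a 5-deoxy upper unit is acid-stable.

**Compound list**
1 | 1-(5-bromo-2,4-dihydroxyphenyl)ethan-1-one | CC(=O)c1cc(Br)c(O)cc1O | starting material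
2 | 1-[4-(benzyloxy)-5-bromo-2-hydroxyphenyl]ethan-1-one | CC(=O)c1cc(Br)c(OCc2ccccc2)cc1O | intermediate
3 | 1-[2-(allyloxy)-4-(benzyloxy)-5-bromophenyl]ethan-1-one | CC(=O)c1cc(Br)c(OCc2ccccc2)cc1OCC=C | intermediate
4 | 4-(benzyloxy)benzaldehyde | O=Cc1ccc(OCc2ccccc2)cc1 | starting material
5 | (E)-1-[2-(allyloxy)-4-(benzyloxy)-5-bromophenyl]-3-[4-(benzyloxy)phenyl]prop-2-en-1-one | C=CCOc1cc(OCc2ccccc2)c(Br)cc1C(=O)/C=C/c1ccc(OCc2ccccc2)cc1 | intermediate
6 | [2-(allyloxy)-4-(benzyloxy)-5-bromophenyl]{(2R,3S)-3-[4-(benzyloxy)phenyl]oxiran-2-yl}methanone | O(Cc1ccccc1)c1ccc(cc1)[C@@H]1O[C@H]1C(=O)c1cc(Br)c(OCc2ccccc2)cc1OCC=C | intermediate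
7 | [2-(allyloxy)-4-(benzyloxy)-5-bromophenyl]{(2S,3S)-3-[4-(benzyloxy)phenyl]oxiran-2-yl}methanol, carbinol epimers | O(Cc1ccccc1)c1ccc(cc1)[C@@H]1O[C@H]1C(O)c1cc(Br)c(OCc2ccccc2)cc1OCC=C | intermediate
8 | 5-(benzyloxy)-4-bromo-2-[{(2S,3S)-3-[4-(benzyloxy)phenyl]oxiran-2-yl}(hydroxy)methyl]phenol, carbinol epimers | O(Cc1ccccc1)c1ccc(cc1)[C@@H]1O[C@H]1C(O)c1cc(Br)c(OCc2ccccc2)cc1O | intermediate
9 | (−)-epicatechin, (2R,3R) | Oc1cc(O)c2C[C@@H](O)[C@@H](c3ccc(O)c(O)c3)Oc2c1 | starting material
10 | 5,7,3',4'-tetra-O-benzyl-(−)-epicatechin | O(Cc1ccccc1)c1cc(OCc2ccccc2)c2C[C@@H](O)[C@@H](c3ccc(OCc4ccccc4)c(OCc4ccccc4)c3)Oc2c1 | intermediate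
11 | 8-bromo-5,7,3',4'-tetra-O-benzyl-(−)-epicatechin | O(Cc1ccccc1)c1cc(OCc2ccccc2)c2C[C@@H](O)[C@@H](c3ccc(OCc4ccccc4)c(OCc4ccccc4)c3)Oc2c1Br | intermediate
12 | 8-bromo-3,5,7,3',4'-penta-O-benzyl-(−)-epicatechin | O(Cc1ccccc1)c1cc(OCc2ccccc2)c2C[C@@H](OCc3ccccc3)[C@@H](c3ccc(OCc4ccccc4)c(OCc4ccccc4)c3)Oc2c1Br | intermediate
13 | (2R,3S)-7-(benzyloxy)-2-[4-(benzyloxy)phenyl]-6-bromochromane-3,4-diol, 2,3-trans, C4 epimers | O(Cc1ccccc1)c1ccc([C@H]2Oc3cc(OCc4ccccc4)c(Br)cc3C(O)[C@@H]2O)cc1 | intermediate
14 | (2R,3S)-7-(benzyloxy)-2-[4-(benzyloxy)phenyl]-6-bromo-3-hydroxychroman-4-ylium (quinone-methide-type cation) | O(Cc1ccccc1)c1ccc([C@H]2Oc3cc(OCc4ccccc4)c(Br)cc3[CH+][C@@H]2O)cc1 | intermediate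
15 | protected, doubly bromine-capped biflavanoid, upper (2R,3S,4S), lower (2R,3R) | O(Cc1ccccc1)c1ccc([C@H]2Oc3cc(OCc4ccccc4)c(Br)cc3[C@@H](c3c(OCc4ccccc4)c(Br)c4c(c3OCc3ccccc3)C[C@@H](OCc3ccccc3)[C@@H](c3ccc(OCc5ccccc5)c(OCc5ccccc5)c3)O4)[C@@H]2O)cc1 | intermediate
16 | target, upper (2R,3S,4S), lower (2R,3R) | Oc1ccc([C@H]2Oc3cc(O)ccc3[C@@H](c3c(O)cc4c(c3O)C[C@@H](O)[C@@H](c3ccc(O)c(O)c3)O4)[C@@H]2O)cc1 | target

**Step count**
Total steps: 11. Longest linear sequence: 8 (steps 1–6, 10, 11).

**Steps most likely to fail**

1. Step 10 (Proposed new method).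
   - What may go wrong: the carbinol carbon may ionise before ring closure, with loss of cyclic facial control at C4. A hydride shift may follow epoxide opening (Meinwald-type rearrangement). The cation that carries a free 3-hydroxyl may show insufficient α/β facial selectivity.
   - Fallback: it uses known chemistry, sets out from 8 and comes back at 15. Compound 8 is cyclised alone with catalytic camphorsulfonic acid in CH2Cl2 at −40 °C, and flavan-3,4-diol 13 is isolated. Ac2O/pyridine converts it into the 3,4-di-O-acetate F1. BF3·OEt2 in CH2Cl2 at −78 → −30 °C with 12 ionises the 4-acetate under anchimeric assistance of the 3-acetate. The resulting cis-fused dioxolanylium ion covers the β face, so the arene can enter only from the α face and should give the 3-O-acetyl biflavanoid F2. K2CO3 in MeOH/THF then removes the acetate to give 15.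

2. Step 4.
   - What may go wrong: enantiofacial discrimination may be insufficient or turnover slow, because the ortho-allyloxy group twists the aroyl group and may fit the peptide helix poorly. Any minor enantiomer would in any case become a separable diastereomer after coupling with enantiopure 12.
   - Fallback: it sets out from 5 and comes back at 7. iBu2AlH in toluene at −78 °C reduces the enone in the 1,2-sense to the allylic alcohol F3, whose carbinol configuration is irrelevant. A Shi epoxidation follows, with the enantiomer of the fructose-derived ketone (made from L-sorbose), KHSO5 and K2CO3 buffer in MeCN/dimethoxymethane/H2O at 0 °C. This sets the (S,S)-oxirane by reagent control on the trans-disubstituted styrene-type alkene, which is more reactive than the terminal allyl ether, and gives 7.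

3. Step 6.
   - What may go wrong: the oxirane may open prematurely under base, either by 5-exo closure through the phenoxide or by attack of the amine at the benzylic carbon, during deallylation or handling.
   - Fallback: it sets out from 6 and comes back at 13. The same Pd(PPh3)4/morpholine deallylation is run at the ketone stage. The 2'-hydroxy epoxy ketone F4 released there should close spontaneously by attack of the phenol at the β-carbon, which is the ring closure of the Algar–Flynn–Oyamada reaction. This gives the (2R,3R)-trans-dihydroflavonol F5. NaBH4 in THF/MeOH reduces F5 to one C4 epimer of 13, which is isolated and submitted to 12 and BF3·OEt2 as in the second stage of step 10.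

**Further compounds**
F1 | step 10 | (2R,3R)-7-(benzyloxy)-2-[4-(benzyloxy)phenyl]-6-bromochromane-3,4-diyl diacetate, C4 epimers | O(Cc1ccccc1)c1ccc([C@H]2Oc3cc(OCc4ccccc4)c(Br)cc3C(OC(C)=O)[C@@H]2OC(C)=O)cc1
F2 | step 10 | 3-O-acetyl derivative of the protected, doubly bromine-capped biflavanoid | O(Cc1ccccc1)c1ccc([C@H]2Oc3cc(OCc4ccccc4)c(Br)cc3[C@@H](c3c(OCc4ccccc4)c(Br)c4c(c3OCc3ccccc3)C[C@@H](OCc3ccccc3)[C@@H](c3ccc(OCc5ccccc5)c(OCc5ccccc5)c3)O4)[C@@H]2OC(C)=O)cc1
F3 | step 4 | (E)-1-[2-(allyloxy)-4-(benzyloxy)-5-bromophenyl]-3-[4-(benzyloxy)phenyl]prop-2-en-1-ol, racemic carbinol | O(Cc1ccccc1)c1ccc(cc1)/C=C/C(O)c1cc(Br)c(OCc2ccccc2)cc1OCC=C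
F4 | step 6 | [4-(benzyloxy)-5-bromo-2-hydroxyphenyl]{(2R,3S)-3-[4-(benzyloxy)phenyl]oxiran-2-yl}methanone | O(Cc1ccccc1)c1ccc(cc1)[C@@H]1O[C@H]1C(=O)c1cc(Br)c(OCc2ccccc2)cc1O
F5 | step 6 | (2R,3R)-7-(benzyloxy)-2-[4-(benzyloxy)phenyl]-6-bromo-3-hydroxychroman-4-one | O(Cc1ccccc1)c1ccc([C@H]2Oc3cc(OCc4ccccc4)c(Br)cc3C(=O)[C@@H]2O)cc1
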